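(Readings and results were computed on assumed constants; the scatter is artificial.)

We begin with the easy step, the balance of the starting material, whose charge we call c, in closed flasks that differ in c while the partner charge stays fixed.

the same everywhere: partner 0.198 M

|  | starting material | remark | time |
|---|---|---|---|
| Friday's | 0.0094 M | run made earlier |  |
| Monday's | 0.18 M | run made earlier |  |
| alpha | 0.015 M |  | 8.0 min |
| eta | 0.030 M |  | 8.0 min |
| delta | 0.060 M |  | 8.0 min |
| zeta | 0.12 M |  | 8.0 min |
| theta | 0.20 M |  | 8.0 min |

| run | time / min | first product / % | starting material / % |
|---|---|---|---|
| Friday's | 1.33 | 10.9 | 88.9 |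
| Friday's | 2.50 | 11.5 | 87.6 |
| Friday's | 4.00 | 12.7 | 87.8 |
| Friday's | 5.00 | 13.0 | 87.1 |
| Friday's | 6.00 | 13.0 | 87.3 |
| Friday's | 8.00 | 12.2 | 87.2 |
| Monday's | 0.667 | 8.4 | 92.6 |
| Monday's | 1.00 | 9.1 | 91.2 |
| Monday's | 2.00 | 11.3 | 89.2 |
| Monday's | 3.00 | 12.0 | 88.8 |
| Monday's | 5.00 | 10.3 | 88.0 |
| Monday's | 8.00 | 11.3 | 88.9 |

(each reading ± 0.5 percentage points)

- "hardly changes" means that all values lie within two and a half points (for a concentration: within two and a half percent of the largest)

- [first product] at the end for alpha, eta, delta, zeta, theta, in this order
- how the row runs (falls all the way / falls, then rises / hardly changes / rises all the way / rises, then falls)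

In Friday's run at 8.00 min, first product and starting material sum to 99.4% of c, and in Monday's run at 8.00 min to 100%, so within a scatter of 0.5 percentage points per reading the lost starting material is found as first product. Averaged over the last 3 readings, the first product stands at s_F = 12.7% in Friday's run and s_M = 11.2% in Monday's run, and this s, the plateau share of c held by the first product once it stops rising, is the quantity we carry.

Monday's run is the close neighbour of theta, with the same partner charge of 0.198 M and c of 0.18 M against 0.20 M. Its c is 19.1 times Friday's, yet s differs by 1.5 points, so the product follows the charge. Monday's first product reads 0.0202 M, less than the partner charge, so on the readings making it does not use up that charge. Theta has the partner as limiting reagent by charge, less than its starting material, but on our reckoning s_M times c gives 0.0224 M for theta, and s_F times c gives 0.00191 M for alpha, so we expect a rising row.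

The forecast reads the plateaus as “a fast reversible step” and gives 0.00188 M, 0.00373 M, 0.00733 M, 0.0142 M and 0.0227 M, so that the row rises all the way; its figures for alpha and theta differ slightly from ours.

The flask gives 0.00185 M, 0.00367 M, 0.00721 M, 0.0139 M and 0.0222 M, and the row rises all the way.

    starting material + partner → first product + released group (k = 0.0168 M⁻¹ s⁻¹)
    partner + first product → double product + released group (k = 3.66 × 10⁻⁴ M⁻¹ s⁻¹)
    partner + double product → tris adduct + released group (k = 0.0217 M⁻¹ s⁻¹)
    partner → decomposed reagent (k = 0.0250 s⁻¹)

In alpha the partner stands at 0% of its charge at the end, with decomposed reagent at 0.196 M beside released group at 0.00186 M. The largest single effect on alpha's first product comes from the reaction of partner to decomposed reagent: alpha without that reaction ends at 0.0115 M instead of 0.00185 M. The share still carried over, for s_M on theta gave 0.0224 M against 0.0222 M, and s_F on alpha gave 0.00191 M against 0.00185 M.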